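## Retrosynthetic overview

1. Target ⇐ fluoride desilylation ⇐ Steglich acylation of the C8 hydroxyl with silyl-protected 4-hydroxybenzoic acid ⇐ anti-selective hydroboration of the C7=C8 alkene of a guaia-1(10),7-diene 4,6-bis(silyl ether), which sets C7 and C8 from C6.
2. That hydroazulene diene ⇐ new anionic [2,3]-Wittig ring expansion of a 2-(cyclopentenyl)-2-methyl-5-isopropyl-3,6-dihydro-2H-pyran. It makes the C5–C6 bond, the C5 and C6 stereocentres and the tetrasubstituted C1=C10 alkene as the seven-membered ring forms.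
3. Dihydropyran ⇐ ring-closing metathesis ⇐ O-alkylation (2-isopropylallyl bromide) of a tertiary homoallylic alcohol ⇐ catalytic asymmetric allylation of a cyclopentenyl methyl ketone (sets C10, whose chirality is relayed to C5 and C6).
4. Cyclopentenyl methyl ketone ⇐ aldol cyclocondensation of a keto aldehyde ⇐ (R)-2-methylglycidol (C4 carbinol from the chiral pool) plus a 3-oxobutyl Grignard equivalent.
5. Ring order: cyclopentene first, then a temporary dihydropyran, then the cycloheptadiene by ring expansion. Guaiane numbering is used for C1–C10: C4 C(OH)Me, C5 ring-fusion CH, C6 CHOH, C7 CH-iPr, C8 CH-O-ester, C9 CH2, C10=C1 alkene.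

Assumption: the (R,R) antipode of the DuPHOS ligand in step 5 is taken to be the one that sends the allyl group to the Si face of the ketone; if the sense is the reverse, the (S,S) ligand is used and nothing else changes.

## Route

Step 1
Reactants: 1, 2-(2-bromoethyl)-2-methyl-1,3-dioxolane; 2, (R)-2-methylglycidol [(2R)-(2-methyloxiran-2-yl)methanol]
Product: 4 (S)-2-methyl-5-(2-methyl-1,3-dioxolan-2-yl)pentane-1,2-diol, via Grignard reagent 3 (not isolated)
Conditions: 1 (2.4 equiv), Mg, THF, 25–30 °C; then 2 (1.0 equiv), CuI (10 mol%), THF, −30 → 0 °C; aq. NH4Cl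
Reagents that add atoms: none
Why: Copper-catalysed SN2 opening of the 2,2-disubstituted epoxide at its CH2 terminus by the Grignard reagent (one equivalent is spent on the hydroxyl proton); the quaternary carbinol centre (future C4) is not touched and comes from the chiral pool.

Step 2
Reactants: 4, (S)-2-methyl-5-(2-methyl-1,3-dioxolan-2-yl)pentane-1,2-diol
Product: 5 (S)-2-hydroxy-2-methyl-5-(2-methyl-1,3-dioxolan-2-yl)pentanal
Conditions: IBX (1.5 equiv), DMSO, rt
Reagents that add atoms: none
Why: IBX oxidation takes the primary hydroxyl of a 1,2-diol to the α-hydroxy aldehyde without glycol cleavage and cannot oxidise the tertiary hydroxyl.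

Step 3
Reactants: 5, (S)-2-hydroxy-2-methyl-5-(2-methyl-1,3-dioxolan-2-yl)pentanal
Product: 7 (S)-1-(3-hydroxy-3-methylcyclopent-1-en-1-yl)ethan-1-one, via keto aldehyde 6 (not isolated)
Conditions: 1 M HCl, THF, rt; NaHCO3 to pH 7; then pyrrolidine (0.3 equiv), AcOH (0.3 equiv), THF, 40 °C
Reagents that add atoms: water, O
Why: Ketal hydrolysis followed by amine-catalysed intramolecular aldol condensation (5-enolexo); the aldehyde has no α-hydrogen, so only the internal CH2 of the methyl ketone can close the five-membered ring, and the quaternary carbinol centre cannot epimerise.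

Step 4
Reactants: 7, (S)-1-(3-hydroxy-3-methylcyclopent-1-en-1-yl)ethan-1-one
Product: 8 1-[(3S)-3-methyl-3-(triethylsilyloxy)cyclopent-1-en-1-yl]ethan-1-one
Conditions: TESOTf (1.3 equiv), 2,6-lutidine, CH2Cl2, −78 °C
Reagents that add atoms: triethylsilyl triflate (TESOTf), CC[Si](CC)(CC)OS(=O)(=O)C(F)(F)F
Why: Silyl triflate silylation of a tertiary alcohol; the base-stable ether protects the C4 oxygen through the carbanion chemistry.

Step 5
Reactants: 8, 1-[(3S)-3-methyl-3-(triethylsilyloxy)cyclopent-1-en-1-yl]ethan-1-one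
Product: 9 (2S)-2-[(3S)-3-methyl-3-(triethylsilyloxy)cyclopent-1-en-1-yl]pent-4-en-2-ol
Conditions: allylBpin (1.3 equiv), CuF2·2H2O (3 mol%), (R,R)-iPr-DuPHOS (6 mol%), La(OiPr)3 (4.5 mol%), DMF, −40 °C; aq. work-up
Reagents that add atoms: allylboronic acid pinacol ester (allylBpin), C=CCB1OC(C)(C)C(C)(C)O1
Why: Catalytic enantioselective allylboration of a ketone: the bisphosphine-bound allylcopper species (monovalent copper) adds 1,2 to the Si face under reagent control, giving the (S) tertiary carbinol at C10, while 1,4-addition is blocked by the quaternary carbon next to the β-position.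

Step 6
Reactants: 10, propargyl alcohol (prop-2-yn-1-ol)
Product: 11 3-methyl-2-methylidenebutan-1-ol
Conditions: iPrMgCl (2.5 equiv), CuI (10 mol%), Et2O/THF, 0 °C → reflux; aq. NH4Cl
Reagents that add atoms: isopropylmagnesium chloride, CC(C)[Mg]Cl
Why: Hydroxyl-directed, copper-catalysed carbomagnesiation of the propargylic alkoxide places the alkyl group on the internal alkyne carbon and gives the 2-substituted allylic alcohol on protonation.

Step 7
Reactants: 11, 3-methyl-2-methylidenebutan-1-ol
Product: 12 2-(bromomethyl)-3-methylbut-1-ene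
Conditions: PBr3 (0.4 equiv), pyridine (cat.), Et2O, 0 °C
Reagents that add atoms: phosphorus tribromide, BrP(Br)Br
Why: Bromination of a primary allylic alcohol; SN2 and SN2' give the same bromide because the allyl unit is symmetric.

Step 8
Reactants: 9, (2S)-2-[(3S)-3-methyl-3-(triethylsilyloxy)cyclopent-1-en-1-yl]pent-4-en-2-ol; 12, 2-(bromomethyl)-3-methylbut-1-ene
Product: 13 triethyl({(1S)-1-methyl-3-[(2S)-2-[(3-methyl-2-methylidenebutyl)oxy]pent-4-en-2-yl]cyclopent-2-en-1-yl}oxy)silane
Conditions: NaH (1.5 equiv), Bu4NI (10 mol%), DMF, 0 °C; then 12 (2 equiv), 0 °C → rt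
Reagents that add atoms: none
Why: Williamson etherification of the tertiary sodium alkoxide with a reactive allylic bromide; the sodium counter-ion and low temperature keep the anionic oxy-Cope pathway of this 1,5-dien-3-olate slow.

Step 9
Reactants: 13, triethyl({(1S)-1-methyl-3-[(2S)-2-[(3-methyl-2-methylidenebutyl)oxy]pent-4-en-2-yl]cyclopent-2-en-1-yl}oxy)silane
Product: 14 triethyl({(1S)-1-methyl-3-[(2S)-2-methyl-5-(propan-2-yl)-3,6-dihydro-2H-pyran-2-yl]cyclopent-2-en-1-yl}oxy)silane
Conditions: second-generation Grubbs catalyst (5 mol%), CH2Cl2, 40 °C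
Reagents that add atoms: none
Why: Ring-closing metathesis of the allyl and 1,1-disubstituted alkenes to a six-membered ring with a trisubstituted alkene, helped by the quaternary ring carbon; the trisubstituted cyclopentene does not take part.

Step 10
Reactants: 14, triethyl({(1S)-1-methyl-3-[(2S)-2-methyl-5-(propan-2-yl)-3,6-dihydro-2H-pyran-2-yl]cyclopent-2-en-1-yl}oxy)silane
Product: 17 (3S,3aS,4S)-3,8-dimethyl-5-(propan-2-yl)-3,4-bis(triethylsilyloxy)-1,2,3,3a,4,7-hexahydroazulene, via α-lithio ether 15 (not isolated), via lithium alkoxide 16 (not isolated)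
Conditions: s-BuLi (1.3 equiv), THF, −78 °C, 1 h; then TESCl (1.6 equiv), −78 → 0 °C
Reagents that add atoms: triethylsilyl chloride (TESCl), CC[Si](CC)(CC)Cl
Why: Proposed new method: an anionic [2,3]-Wittig ring expansion of a 2-alkenyl-3,6-dihydro-2H-pyran to a cyclohepta-1,4-dien-ol, in which s-BuLi removes the allylic α-oxy proton at C6 and the resulting α-oxyallyl anion attacks the cyclopentenyl CH terminus (C5) through a five-membered, six-electron suprafacial transition state shaped like a bicyclo[3.2.1]octene, so the C10–O bond is exchanged for the C5–C6 bond, the six-membered ether becomes the seven-membered carbocycle and the tetrasubstituted C1=C10 alkene is formed inside the ring with the only possible geometry; the (S) centre at C10 holds the oxygen, and so the incoming carbanion, on the cyclopentene face syn to the C4 silyloxy group, which gives H-5 anti to that group and the C6 oxygen syn to it, and the alkoxide is silylated in the same flask; the closest known reactions are the [2,3]-Wittig rearrangement of acyclic bis-allylic ethers and the Wittig ring contractions of large-ring diallylic ethers, while the [1,2]- and [1,4]-Wittig ring contractions known for α-lithiated dihydropyrans are the expected competitors.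

Step 11
Reactants: 17, (3S,3aS,4S)-3,8-dimethyl-5-(propan-2-yl)-3,4-bis(triethylsilyloxy)-1,2,3,3a,4,7-hexahydroazulene
Product: 19 (3S,3aS,4R,5R,6S)-3,8-dimethyl-5-(propan-2-yl)-3,4-bis(triethylsilyloxy)-1,2,3,3a,4,5,6,7-octahydroazulen-6-ol, via B-alkyl-9-BBN adduct 18 (not isolated)
Conditions: 9-BBN dimer (2.5 equiv), THF, 65 °C; then 3 M NaOH, 30% H2O2, 0 °C → rt
Reagents that add atoms: hydrogen peroxide, OO
Why: Hydroboration–oxidation: 9-BBN adds syn across the trisubstituted C7=C8 bond from the face anti to the allylic C6 silyloxy group with boron on the less substituted C8, so H-7 and the C8 oxygen (stereoretentive oxidation) end cis to each other and trans to the C6 oxygen, and the tetrasubstituted C1=C10 alkene is inert to 9-BBN.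

Step 12
Reactants: 19, (3S,3aS,4R,5R,6S)-3,8-dimethyl-5-(propan-2-yl)-3,4-bis(triethylsilyloxy)-1,2,3,3a,4,5,6,7-octahydroazulen-6-ol; 20, 4-[(tert-butyldimethylsilyl)oxy]benzoic acid
Product: 21 (3S,3aS,4R,5R,6S)-3,8-dimethyl-5-(propan-2-yl)-3,4-bis(triethylsilyloxy)-1,2,3,3a,4,5,6,7-octahydroazulen-6-yl 4-[(tert-butyldimethylsilyl)oxy]benzoate
Conditions: DCC (1.5 equiv), DMAP (0.5 equiv), CH2Cl2, rt → 40 °C
Reagents that add atoms: none
Why: Steglich esterification of the only free hydroxyl (C8); the C–O bond of the alcohol is not broken, so the configuration is kept.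

Step 13
Reactants: 21, (3S,3aS,4R,5R,6S)-3,8-dimethyl-5-(propan-2-yl)-3,4-bis(triethylsilyloxy)-1,2,3,3a,4,5,6,7-octahydroazulen-6-yl 4-[(tert-butyldimethylsilyl)oxy]benzoate
Product: 22 (3S,3aS,4R,5S,6S)-3,4-dihydroxy-3,8-dimethyl-5-(propan-2-yl)-1,2,3,3a,4,5,6,7-octahydroazulen-6-yl 4-hydroxybenzoate
Conditions: HF·pyridine, pyridine, THF, 0 °C → rt
Reagents that add atoms: none
Why: Fluoride-driven cleavage of the two triethylsilyl ethers and the aryl silyl ether in a buffered medium that leaves the benzoate and the tertiary homoallylic alcohol intact.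

## Compound list

1 | 2-(2-bromoethyl)-2-methyl-1,3-dioxolane | CC1(CCBr)OCCO1 | starting material
2 | (R)-2-methylglycidol | C[C@@]1(CO)CO1 | starting material
3 | [2-(2-methyl-1,3-dioxolan-2-yl)ethyl]magnesium bromide | CC1(CC[Mg]Br)OCCO1 | intermediate
4 | (S)-2-methyl-5-(2-methyl-1,3-dioxolan-2-yl)pentane-1,2-diol | C[C@@](O)(CO)CCCC1(C)OCCO1 | intermediate
5 | (S)-2-hydroxy-2-methyl-5-(2-methyl-1,3-dioxolan-2-yl)pentanal | C[C@@](O)(C=O)CCCC1(C)OCCO1 | intermediate
6 | (S)-2-hydroxy-2-methyl-6-oxoheptanal | C[C@@](O)(C=O)CCCC(C)=O | intermediate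
7 | (S)-1-(3-hydroxy-3-methylcyclopent-1-en-1-yl)ethan-1-one | C[C@@]1(O)C=C(C(C)=O)CC1 | intermediate
8 | 1-[(3S)-3-methyl-3-(triethylsilyloxy)cyclopent-1-en-1-yl]ethan-1-one | C[C@@]1(O[Si](CC)(CC)CC)C=C(C(C)=O)CC1 | intermediate
9 | (2S)-2-[(3S)-3-methyl-3-(triethylsilyloxy)cyclopent-1-en-1-yl]pent-4-en-2-ol | C=CC[C@](C)(O)C1=C[C@@](C)(O[Si](CC)(CC)CC)CC1 | intermediate
10 | propargyl alcohol | OCC#C | starting material
11 | 3-methyl-2-methylidenebutan-1-ol | CC(C)C(=C)CO | intermediate
12 | 2-(bromomethyl)-3-methylbut-1-ene | CC(C)C(=C)CBr | intermediate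
13 | 2-isopropylallyl ether of 9 (S at both centres) | C=CC[C@](C)(OCC(=C)C(C)C)C1=C[C@@](C)(O[Si](CC)(CC)CC)CC1 | intermediate
14 | (2S)-2-methyl-2-[(3S)-3-methyl-3-(triethylsilyloxy)cyclopent-1-en-1-yl]-5-(propan-2-yl)-3,6-dihydro-2H-pyran | CC(C)C1=CC[C@](C)(OC1)C2=C[C@@](C)(O[Si](CC)(CC)CC)CC2 | intermediate
15 | 6-lithio derivative of 14 (lithium on the ring OCH carbon) | CC(C)C1=CC[C@](C)(OC1[Li])C2=C[C@@](C)(O[Si](CC)(CC)CC)CC2 | intermediate
16 | lithium (3S,3aS,4S)-3,8-dimethyl-5-(propan-2-yl)-3-(triethylsilyloxy)-1,2,3,3a,4,7-hexahydroazulen-4-olate | CC1=C2CC[C@](C)(O[Si](CC)(CC)CC)[C@@H]2[C@H](O[Li])C(C(C)C)=CC1 | intermediate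
17 | (3S,3aS,4S)-3,8-dimethyl-5-(propan-2-yl)-3,4-bis(triethylsilyloxy)-1,2,3,3a,4,7-hexahydroazulene | CC1=C2CC[C@](C)(O[Si](CC)(CC)CC)[C@@H]2[C@H](O[Si](CC)(CC)CC)C(C(C)C)=CC1 | intermediate
18 | B-alkyl-9-BBN adduct of 17 (boron on C8, cis to H-7, trans to the C6 oxygen) | CC1=C2CC[C@](C)(O[Si](CC)(CC)CC)[C@@H]2[C@H](O[Si](CC)(CC)CC)[C@H](C(C)C)[C@@H](B3C4CCCC3CCC4)C1 | intermediate
19 | (3S,3aS,4R,5R,6S)-3,8-dimethyl-5-(propan-2-yl)-3,4-bis(triethylsilyloxy)-1,2,3,3a,4,5,6,7-octahydroazulen-6-ol | CC1=C2CC[C@](C)(O[Si](CC)(CC)CC)[C@@H]2[C@H](O[Si](CC)(CC)CC)[C@H](C(C)C)[C@@H](O)C1 | intermediate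
20 | 4-[(tert-butyldimethylsilyl)oxy]benzoic acid | CC(C)(C)[Si](C)(C)Oc1ccc(cc1)C(=O)O | starting material
21 | (3S,3aS,4R,5R,6S)-3,8-dimethyl-5-(propan-2-yl)-3,4-bis(triethylsilyloxy)-1,2,3,3a,4,5,6,7-octahydroazulen-6-yl 4-[(tert-butyldimethylsilyl)oxy]benzoate | CC1=C2CC[C@](C)(O[Si](CC)(CC)CC)[C@@H]2[C@H](O[Si](CC)(CC)CC)[C@H](C(C)C)[C@@H](OC(=O)c2ccc(O[Si](C)(C)C(C)(C)C)cc2)C1 | intermediate
22 | (3S,3aS,4R,5S,6S)-3,4-dihydroxy-3,8-dimethyl-5-(propan-2-yl)-1,2,3,3a,4,5,6,7-octahydroazulen-6-yl 4-hydroxybenzoate (CNP0392039.1) | CC1=C2CC[C@](C)(O)[C@@H]2[C@H](O)[C@H](C(C)C)[C@@H](OC(=O)c2ccc(O)cc2)C1 | target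

## Step count and risks

Total step count: 13. Longest linear sequence: 11 steps (steps 1–5 and 8–13; steps 6–7 make the side-chain bromide).

Three steps most likely to fail:

Step 10 (the proposed new ring expansion). The migrating carbon is tertiary and allylic, so [1,2]- and [1,4]-Wittig shifts of the lithiated dihydropyran may compete with the [2,3] pathway. The fallback uses known chemistry, sets out from 13 and postpones the metathesis. s-BuLi (THF, −78 °C) lithiates the OCH2 of the 2-isopropylallyl group to give the α-lithio ether F1. Its ordinary acyclic [2,3]-Wittig rearrangement onto the cyclopentenyl terminus gives the lithium alkoxide F2. TESCl then gives the (Z)-triene bis(silyl ether) F3, which is separated from its E isomer and any C6 epimer. Ring-closing metathesis of F3 (second-generation Grubbs catalyst, CH2Cl2, 40 °C) between the allyl group and the isopropyl-substituted vinyl group closes C7=C8 and comes back to the route at 17.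

Step 8 (etherification of the hindered tertiary alkoxide). It may be slow, or the 1,5-dien-3-olate may undergo anionic oxy-Cope rearrangement. The fallback sets out from 9 (with alcohol 11 as the allyl source) and replaces the SN2 alkylation by a metal-catalysed allylic etherification. Alcohol 11 is converted with methyl chloroformate and pyridine into the allylic methyl carbonate F4. Alcohol 9 is deprotonated with LiHMDS to the lithium alkoxide F5 and transmetalated with CuI to the copper alkoxide F6 (monovalent copper), which is far less prone to oxy-Cope rearrangement. RhCl(PPh3)3 modified with P(OMe)3 (THF, 0 °C → rt) then joins F6 to the allyl unit of F4 and comes back to the route at 13.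

Step 5 (catalyst-controlled allylation next to an existing stereocentre). The diastereomer ratio at C10 may be low, or the facial sense may be the reverse of that assumed. The fallback sets out from 8 and gives up on stereocontrol: allylmagnesium bromide (THF, −78 °C) adds 1,2 to give 9 together with the (2R) epimer F7 in roughly equal amounts. The two are diastereomers because of the C4 centre and are separated by chromatography, and the route is rejoined at 9.

Further compounds
F1 | step 10 | α-lithio derivative of 13 (lithium on the OCH carbon of the 2-isopropylallyl group) | C=CC[C@](C)(OC([Li])C(=C)C(C)C)C1=C[C@@](C)(O[Si](CC)(CC)CC)CC1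
F2 | step 10 | lithium (1S)-1-[(1S,2S,5Z)-2-methyl-5-(pent-4-en-2-ylidene)-2-(triethylsilyloxy)cyclopentyl]-2-(propan-2-yl)prop-2-en-1-olate | C=CC/C(C)=C1/CC[C@](C)(O[Si](CC)(CC)CC)[C@@H]1[C@H](O[Li])C(=C)C(C)C
F3 | step 10 | (1S,2S)-1-methyl-3-[(Z)-pent-4-en-2-ylidene]-2-[(1S)-2-(propan-2-yl)-1-(triethylsilyloxy)prop-2-en-1-yl]-1-(triethylsilyloxy)cyclopentane | C=CC/C(C)=C1/CC[C@](C)(O[Si](CC)(CC)CC)[C@@H]1[C@H](O[Si](CC)(CC)CC)C(=C)C(C)C
F4 | step 8 | methyl (3-methyl-2-methylidenebutyl) carbonate | COC(=O)OCC(=C)C(C)C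
F5 | step 8 | lithium alkoxide of 9 | C=CC[C@](C)(O[Li])C1=C[C@@](C)(O[Si](CC)(CC)CC)CC1
F6 | step 8 | copper alkoxide of 9 | C=CC[C@](C)(O[Cu])C1=C[C@@](C)(O[Si](CC)(CC)CC)CC1
F7 | step 5 | (2R)-2-[(3S)-3-methyl-3-(triethylsilyloxy)cyclopent-1-en-1-yl]pent-4-en-2-ol | C=CC[C@@](C)(O)C1=C[C@@](C)(O[Si](CC)(CC)CC)CC1
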